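The benzene ring, not the lactone, is disconnected. The lactone ring (C1, O2, C3, C4, C4a, C8a) with its C3 stereocentre is built first as an enantiopure 5,6-dihydropyran-2-one, and the alkene between C4a and C8a of that ring is kept to become two carbons of the arene. One photochemical operation then adds C5–C8 from a diazoacetyl side arm and ethoxyacetylene: Wolff shift, ketene–alkyne (2+2) addition, four-electron ring opening and six-electron ring closure give the resorcinol ring with O6 etherified and O8 free. The precursor is the 4-diazoacetyl lactone carrying the silyl-protected (S)-carbinol chain, reached from undec-10-enal through two catalytic asymmetric C–C bond formations.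

Key step: step 11

Remark: atom labels C1–C8a follow the isochroman-1-one numbering of the target and are used for the same atoms in earlier intermediates (C4a and C8a are C4 and C3 of the dihydropyranone).

Step 1
Reactants: 1 undec-10-enal; 2 diethylzinc
Product: 3 (S)-tridec-12-en-3-ol
Conditions: Et2Zn (1.5 equiv), Ti(OiPr)4 (1.2 equiv), (1R,2R)-1,2-bis(trifluoromethanesulfonamido)cyclohexane (2 mol%), toluene, −20 °C; 1 M HCl
Reagents that add atoms: none
Why: Titanium-mediated enantioselective addition of a dialkylzinc to an aldehyde, a reaction that tolerates unbranched aliphatic aldehydes and terminal alkenes; the (1R,2R)-bis(sulfonamide) ligand is expected to deliver ethyl to the Si face of the carbonyl and so set the (S)-carbinol, an assignment to be checked by Mosher ester analysis before the material is carried on.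

Step 2
Reactants: 3 (S)-tridec-12-en-3-ol
Product: 4 (S)-tert-butyldimethyl(tridec-12-en-3-yloxy)silane
Conditions: TBSCl, imidazole, DMF, rt
Reagents that add atoms: tert-butyldimethylsilyl chloride CC(C)(C)[Si](C)(C)Cl
Why: Standard silylation of a secondary alcohol with silyl chloride and imidazole, giving an ether that should survive ozone, carbonate, triflic anhydride, Stille conditions, amide base and light, and that keeps the hydroxyl from intercepting the ketenes of step 11.

Step 3
Reactants: 4 (S)-tert-butyldimethyl(tridec-12-en-3-yloxy)silane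
Product: 6 (S)-10-(tert-butyldimethylsilyloxy)dodecanal, via ozonide 5 (not isolated)
Conditions: O3, CH2Cl2, −78 °C; then PPh3, −78 °C → rt
Reagents that add atoms: ozone [O-][O+]=O
Why: Ozonolysis of the terminal alkene with reduction of the ozonide by the phosphine removes one carbon and exposes the aldehyde without touching the silyl ether or the stereocentre.

Step 4
Reactants: 7 methyl acetoacetate
Product: 8 methyl 3-(trimethylsilyloxy)but-2-enoate
Conditions: Me3SiCl, Et3N, hexane, rt
Reagents that add atoms: chlorotrimethylsilane C[Si](C)(C)Cl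
Why: O-Silylation of the enol of a β-keto ester by silyl chloride and amine base, the usual first stage toward a bis-silyl dienolate.

Step 5
Reactants: 8 methyl 3-(trimethylsilyloxy)but-2-enoate
Product: 9 1-methoxy-1,3-bis(trimethylsilyloxy)buta-1,3-diene
Conditions: LiN(iPr)2, THF, −78 °C; Me3SiCl, −78 → 0 °C
Reagents that add atoms: chlorotrimethylsilane C[Si](C)(C)Cl
Why: γ-Deprotonation of the silyl enol ether ester by the lithium amide and O-silylation of the ester dienolate give the 1,3-bis(siloxy)diene, which is to be used freshly distilled because it hydrolyses easily.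

Step 6
Reactants: 6 (S)-10-(tert-butyldimethylsilyloxy)dodecanal; 9 1-methoxy-1,3-bis(trimethylsilyloxy)buta-1,3-diene
Product: 11 methyl (5R,14S)-14-(tert-butyldimethylsilyloxy)-5-hydroxy-3-oxohexadecanoate, via bis-silyl aldol adduct 10 (not isolated)
Conditions: Ti(OiPr)4 (10 mol%), (S)-BINOL (10 mol%), 4 Å MS, THF, −78 °C → rt; then PPTS, MeOH, 0 °C
Reagents that add atoms: none
Why: Catalytic asymmetric vinylogous Mukaiyama aldol addition in which the diene reacts through its terminal CH2 with the titanium–BINOL-activated aldehyde; the (S)-ligand is expected to direct attack to the Si face and so set C5 as (R) independently of the remote silyloxy centre, and buffered methanolysis then strips only the trimethylsilyl groups.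

Step 7
Reactants: 11 methyl (5R,14S)-14-(tert-butyldimethylsilyloxy)-5-hydroxy-3-oxohexadecanoate
Product: 12 (R)-6-[(S)-9-(tert-butyldimethylsilyloxy)undecyl]-4-hydroxy-5,6-dihydro-2H-pyran-2-one
Conditions: K2CO3, MeOH, rt; then 1 M HCl to pH 3, 0 °C
Reagents that add atoms: none
Why: Base-mediated lactonisation (intramolecular transesterification) of a δ-hydroxy-β-keto ester, which does not break the C–O bond of the carbinol, so that the (R) centre becomes C3 of the future isochromanone unchanged.

Step 8
Reactants: 12 (R)-6-[(S)-9-(tert-butyldimethylsilyloxy)undecyl]-4-hydroxy-5,6-dihydro-2H-pyran-2-one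
Product: 13 (R)-6-[(S)-9-(tert-butyldimethylsilyloxy)undecyl]-2-oxo-5,6-dihydro-2H-pyran-4-yl trifluoromethanesulfonate
Conditions: Tf2O, Et3N, CH2Cl2, −78 °C
Reagents that add atoms: trifluoromethanesulfonic anhydride O=S(=O)(OS(=O)(=O)C(F)(F)F)C(F)(F)F
Why: O-Sulfonylation of the enolised 1,3-dicarbonyl (a vinylogous acid) with triflic anhydride gives the enol triflate at the carbon that is to become C4a.

Step 9
Reactants: 13 (R)-6-[(S)-9-(tert-butyldimethylsilyloxy)undecyl]-2-oxo-5,6-dihydro-2H-pyran-4-yl trifluoromethanesulfonate
Product: 15 (R)-4-acetyl-6-[(S)-9-(tert-butyldimethylsilyloxy)undecyl]-5,6-dihydro-2H-pyran-2-one, via ethoxyvinyl diene 14 (not isolated)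
Conditions: tributyl(1-ethoxyvinyl)stannane, Pd(PPh3)4 (5 mol%), LiCl, 1,4-dioxane, 90 °C; then 1 M HCl, THF, 0 °C
Reagents that add atoms: tributyl(1-ethoxyvinyl)stannane CCCC[Sn](CCCC)(CCCC)C(=C)OCC; water O
Why: Stille coupling of an electron-poor enol triflate with an α-alkoxyvinylstannane, assisted by chloride, followed by hydrolysis of the enol ether under acid too mild to cleave the secondary silyl ether, installs the acetyl group.

Step 10
Reactants: 15 (R)-4-acetyl-6-[(S)-9-(tert-butyldimethylsilyloxy)undecyl]-5,6-dihydro-2H-pyran-2-one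
Product: 17 (R)-4-(2-diazoacetyl)-6-[(S)-9-(tert-butyldimethylsilyloxy)undecyl]-5,6-dihydro-2H-pyran-2-one, via trifluoroacetyl diketone 16 (not isolated)
Conditions: LiN(SiMe3)2 (1.1 equiv), THF, −78 °C; CF3CO2CH2CF3, −78 °C; cold 5% HCl work-up; then MsN3, Et3N, H2O (1 equiv), MeCN, rt
Reagents that add atoms: methanesulfonyl azide CS(=O)(=O)N=[N+]=[N-]
Why: Detrifluoroacetylative diazo transfer, the standard route to α'-diazo enones: kinetic deprotonation of the methyl ketone at −78 °C and C-trifluoroacetylation give diketone 16, whose enolate accepts the diazo group from the sulfonyl azide and loses the trifluoroacetyl group as a sulfonamide, whereas the acid chloride–diazomethane alternative would suffer dipolar cycloaddition to the doubly activated alkene.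

Step 11
Reactants: 17 (R)-4-(2-diazoacetyl)-6-[(S)-9-(tert-butyldimethylsilyloxy)undecyl]-5,6-dihydro-2H-pyran-2-one; 18 ethoxyacetylene
Product: 23 (R)-6-ethoxy-8-hydroxy-3-[(S)-9-(tert-butyldimethylsilyloxy)undecyl]isochroman-1-one, via vinylketene 19 (not isolated), via vinylcyclobutenone 20 (not isolated), via dienylketene 21 (not isolated), via cyclohexadienone 22 (not isolated)
Conditions: hν (300 nm lamps, Pyrex), 18 (3 equiv), degassed ClCH2CH2Cl (0.05 M), rt; then 80 °C, sealed tube, dark
Reagents that add atoms: none
Why: Light expels N2 from 17 and C4a shifts from the acyl carbon to the diazo carbon (Wolff rearrangement, forming C4a–C5), so that the former carbonyl carbon becomes the ketene carbon of 19, conjugated with the C4a=C8a alkene. The ynol ether adds across the ketene C=C bond in a (2+2) cycloaddition, its unsubstituted carbon bonding to the ketene carbon (C7–C8) and its oxygen-bearing carbon to C5 (C5–C6), which gives 20; four-electron electrocyclic opening of the strained ring gives 21, thermal disrotatory six-electron electrocyclisation closes the only new ring, the benzene ring, through C8–C8a, and enolisation of 22 delivers the phenol. The closest known reaction type is the photochemical Wolff variant of the Danheiser benzannulation of α-diazo enones with alkoxy- and siloxyalkynes; here the enone sits inside an unsaturated lactone, which is a new substrate for a known reaction type. No stereocentre is created, and C3 and the side-chain carbinol take no part. The selectivity needed is the orientation of the ketene–alkyne addition, which the polarisation of ethoxyacetylene (nucleophilic terminal carbon, electrophilic ketene carbon) secures, placing OEt on C6 and the free hydroxyl on C8 next to the lactone carbonyl. Light of 300 nm is chosen so that the diazo ketone absorbs and the lactone chromophore does not, and the excess of alkyne at low concentration is meant to outrun capture of the ketene by the phenol being formed.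

Step 12
Reactants: 23 (R)-6-ethoxy-8-hydroxy-3-[(S)-9-(tert-butyldimethylsilyloxy)undecyl]isochroman-1-one
Product: 24 (R)-6,8-dihydroxy-3-[(S)-9-hydroxyundecyl]isochroman-1-one
Conditions: AlCl3 (8 equiv), EtSH–CH2Cl2, 0 °C → rt; then 1 M HCl, THF, rt
Reagents that add atoms: none
Why: Hard Lewis acid–soft nucleophile dealkylation of an aryl alkyl ether, in which the thiol attacks the primary ethyl carbon of the aluminium-complexed ether; the side-chain oxygen ends as an aluminium alkoxide that is not a leaving group (boron tribromide would instead risk turning this secondary carbinol into a bromide), the secondary C3–O bond of the lactone is far less open to SN2 attack than the ethyl group, and the acidic work-up completes removal of the silyl group.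

Compound list
1 | undec-10-enal | C=CCCCCCCCCC=O | starting material
2 | diethylzinc | CC[Zn]CC | starting material
3 | (S)-tridec-12-en-3-ol | CC[C@H](O)CCCCCCCCC=C | intermediate
4 | (S)-tert-butyldimethyl(tridec-12-en-3-yloxy)silane | CC[C@H](O[Si](C)(C)C(C)(C)C)CCCCCCCCC=C | intermediate
5 | 3-[(S)-9-(tert-butyldimethylsilyloxy)undecyl]-1,2,4-trioxolane (ozonide, epimers at the ring carbon) | CC[C@H](O[Si](C)(C)C(C)(C)C)CCCCCCCCC1OCOO1 | intermediate (not isolated)
6 | (S)-10-(tert-butyldimethylsilyloxy)dodecanal | CC[C@H](O[Si](C)(C)C(C)(C)C)CCCCCCCCC=O | intermediate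
7 | methyl acetoacetate | CC(=O)CC(=O)OC | starting material
8 | methyl 3-(trimethylsilyloxy)but-2-enoate (alkene geometry not consequential) | CC(O[Si](C)(C)C)=CC(=O)OC | intermediate
9 | 1-methoxy-1,3-bis(trimethylsilyloxy)buta-1,3-diene (alkene geometry not consequential) | COC(O[Si](C)(C)C)=CC(=C)O[Si](C)(C)C | intermediate
10 | methyl (5R,14S)-14-(tert-butyldimethylsilyloxy)-3,5-bis(trimethylsilyloxy)hexadec-2-enoate | CC[C@H](O[Si](C)(C)C(C)(C)C)CCCCCCCC[C@@H](O[Si](C)(C)C)CC(O[Si](C)(C)C)=CC(=O)OC | intermediate (not isolated)
11 | methyl (5R,14S)-14-(tert-butyldimethylsilyloxy)-5-hydroxy-3-oxohexadecanoate | CC[C@H](O[Si](C)(C)C(C)(C)C)CCCCCCCC[C@@H](O)CC(=O)CC(=O)OC | intermediate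
12 | (R)-6-[(S)-9-(tert-butyldimethylsilyloxy)undecyl]-4-hydroxy-5,6-dihydro-2H-pyran-2-one | CC[C@H](O[Si](C)(C)C(C)(C)C)CCCCCCCC[C@@H]1CC(O)=CC(=O)O1 | intermediate
13 | (R)-6-[(S)-9-(tert-butyldimethylsilyloxy)undecyl]-2-oxo-5,6-dihydro-2H-pyran-4-yl trifluoromethanesulfonate | CC[C@H](O[Si](C)(C)C(C)(C)C)CCCCCCCC[C@@H]1CC(OS(=O)(=O)C(F)(F)F)=CC(=O)O1 | intermediate
14 | (R)-4-(1-ethoxyvinyl)-6-[(S)-9-(tert-butyldimethylsilyloxy)undecyl]-5,6-dihydro-2H-pyran-2-one | CC[C@H](O[Si](C)(C)C(C)(C)C)CCCCCCCC[C@@H]1CC(C(=C)OCC)=CC(=O)O1 | intermediate (not isolated)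
15 | (R)-4-acetyl-6-[(S)-9-(tert-butyldimethylsilyloxy)undecyl]-5,6-dihydro-2H-pyran-2-one | CC[C@H](O[Si](C)(C)C(C)(C)C)CCCCCCCC[C@@H]1CC(C(C)=O)=CC(=O)O1 | intermediate
16 | (R)-6-[(S)-9-(tert-butyldimethylsilyloxy)undecyl]-4-(4,4,4-trifluoro-3-oxobutanoyl)-5,6-dihydro-2H-pyran-2-one | CC[C@H](O[Si](C)(C)C(C)(C)C)CCCCCCCC[C@@H]1CC(C(=O)CC(=O)C(F)(F)F)=CC(=O)O1 | intermediate (not isolated)
17 | (R)-4-(2-diazoacetyl)-6-[(S)-9-(tert-butyldimethylsilyloxy)undecyl]-5,6-dihydro-2H-pyran-2-one | CC[C@H](O[Si](C)(C)C(C)(C)C)CCCCCCCC[C@@H]1CC(C(=O)C=[N+]=[N-])=CC(=O)O1 | intermediate (key-step precursor)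
18 | ethoxyacetylene | CCOC#C | starting material
19 | (R)-6-[(S)-9-(tert-butyldimethylsilyloxy)undecyl]-4-(2-oxoethenyl)-5,6-dihydro-2H-pyran-2-one | CC[C@H](O[Si](C)(C)C(C)(C)C)CCCCCCCC[C@@H]1CC(C=C=O)=CC(=O)O1 | intermediate (not isolated)
20 | (6R)-6-[(S)-9-(tert-butyldimethylsilyloxy)undecyl]-4-(2-ethoxy-4-oxocyclobut-2-en-1-yl)-5,6-dihydro-2H-pyran-2-one (epimers at the cyclobutene carbon) | CC[C@H](O[Si](C)(C)C(C)(C)C)CCCCCCCC[C@@H]1CC(C2C(=O)C=C2OCC)=CC(=O)O1 | intermediate (not isolated)
21 | (R)-6-[(S)-9-(tert-butyldimethylsilyloxy)undecyl]-4-[(1E)-2-ethoxy-4-oxobuta-1,3-dien-1-yl]-5,6-dihydro-2H-pyran-2-one | CC[C@H](O[Si](C)(C)C(C)(C)C)CCCCCCCC[C@@H]1CC(/C=C(\C=C=O)OCC)=CC(=O)O1 | intermediate (not isolated)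
22 | (3R)-6-ethoxy-3-[(S)-9-(tert-butyldimethylsilyloxy)undecyl]-3,4-dihydro-1H-isochromene-1,8(8aH)-dione (epimers at C8a) | CC[C@H](O[Si](C)(C)C(C)(C)C)CCCCCCCC[C@@H]1CC2=CC(OCC)=CC(=O)C2C(=O)O1 | intermediate (not isolated)
23 | (R)-6-ethoxy-8-hydroxy-3-[(S)-9-(tert-butyldimethylsilyloxy)undecyl]isochroman-1-one | CC[C@H](O[Si](C)(C)C(C)(C)C)CCCCCCCC[C@@H]1Cc2cc(OCC)cc(O)c2C(=O)O1 | intermediate (key-step product)
24 | (R)-6,8-dihydroxy-3-[(S)-9-hydroxyundecyl]isochroman-1-one | CC[C@H](O)CCCCCCCC[C@@H]1Cc2cc(O)cc(O)c2C(=O)O1 | target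

Total step count: 12. Longest linear sequence: 10 steps (1–3, then 6–12); steps 4 and 5 form a two-step side branch.

Steps most likely to fail

1. Step 11. The photolysis may not funnel cleanly into the Wolff shift (carbene insertion or addition to the alkyne instead). The electron-poor vinylketene may be captured by the phenol as it forms. The six-electron closure onto the ester-bearing C8a may lag, so that the dienylketene oligomerises. The fallback builds the lactone onto a preformed arene with known chemistry; it sets out from 4 and comes back at 24. The alkene of 4 would be epoxidised with mCPBA to the epoxide F1, a pair of epimers at the new centre. Hydrolytic kinetic resolution with (R,R)-(salen)Co(OAc) and water should leave the (R)-epoxide F2, the other epimer being removed as its diol. Opening at the terminal carbon with 3,5-dimethoxyphenylmagnesium bromide and catalytic CuI should give the homobenzylic alcohol F3 with C3 already (R). Bromination with NBS para to one methoxy group and ortho to the side chain gives the aryl bromide F4. Carbonylative lactonisation (Pd(OAc)2, Xantphos, CO, Et3N, toluene, 100 °C) then closes the dimethoxy lactone F5. The AlCl3–EtSH treatment of step 12, applied to F5, should remove both methyl ethers and the silyl group and give 24.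

2. Step 10. The amide base may remove a C4 proton (γ to the lactone carbonyl) in competition with the acetyl proton. β-Elimination of the carboxylate would then open the lactone to a dienoic acid. The amine base of the second stage could trigger the same elimination more slowly. The fallback avoids the lithium enolate; it sets out from 13 and comes back at 17. The Stille coupling of step 9 would be run as before, but the ethoxyvinyl diene 14 would be treated with NBS in THF–water at 0 °C instead of acid. This should give the bromomethyl ketone F6 directly. Brief exposure of F6 to N,N'-ditosylhydrazine and DBU in THF at 0 °C, the established conversion of α-bromo carbonyl compounds into diazo carbonyl compounds, should then give 17.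

3. Step 6. Facial selectivity with an unbranched aliphatic aldehyde may be incomplete. The resulting C5 epimer could not be separated, because the other stereocentre lies nine carbons away. The fallback sets the centre by hydrogenation; it sets out from 6 and comes back at 11. Homologation of 6 with ethyl diazoacetate and catalytic SnCl2 (Roskamp reaction) should give the β-keto ester F7. Noyori hydrogenation with RuCl2[(R)-BINAP] under H2 in ethanol should give the (3R)-hydroxy ester F8, in the same sense as the reduction of methyl acetoacetate to the (R)-hydroxy ester. Claisen condensation of F8 with an excess of the lithium enolate of methyl acetate (LiN(iPr)2, THF, −78 → −30 °C) then gives 11.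

Further compounds
F1 | step 11 | tert-butyldimethyl{[(3S)-11-(oxiran-2-yl)undecan-3-yl]oxy}silane (both epimers at the oxirane carbon) | CC[C@H](O[Si](C)(C)C(C)(C)C)CCCCCCCCC1CO1
F2 | step 11 | tert-butyldimethyl{[(3S)-11-[(2R)-oxiran-2-yl]undecan-3-yl]oxy}silane | CC[C@H](O[Si](C)(C)C(C)(C)C)CCCCCCCC[C@@H]1CO1
F3 | step 11 | (2R,11S)-11-(tert-butyldimethylsilyloxy)-1-(3,5-dimethoxyphenyl)tridecan-2-ol | CC[C@H](O[Si](C)(C)C(C)(C)C)CCCCCCCC[C@@H](O)Cc1cc(OC)cc(OC)c1
F4 | step 11 | (2R,11S)-1-(2-bromo-3,5-dimethoxyphenyl)-11-(tert-butyldimethylsilyloxy)tridecan-2-ol | CC[C@H](O[Si](C)(C)C(C)(C)C)CCCCCCCC[C@@H](O)Cc1cc(OC)cc(OC)c1Br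
F5 | step 11 | (R)-3-[(S)-9-(tert-butyldimethylsilyloxy)undecyl]-6,8-dimethoxyisochroman-1-one | CC[C@H](O[Si](C)(C)C(C)(C)C)CCCCCCCC[C@@H]1Cc2cc(OC)cc(OC)c2C(=O)O1
F6 | step 10 | (R)-4-(2-bromoacetyl)-6-[(S)-9-(tert-butyldimethylsilyloxy)undecyl]-5,6-dihydro-2H-pyran-2-one | CC[C@H](O[Si](C)(C)C(C)(C)C)CCCCCCCC[C@@H]1CC(C(=O)CBr)=CC(=O)O1
F7 | step 6 | ethyl (S)-12-(tert-butyldimethylsilyloxy)-3-oxotetradecanoate | CC[C@H](O[Si](C)(C)C(C)(C)C)CCCCCCCCC(=O)CC(=O)OCC
F8 | step 6 | ethyl (3R,12S)-12-(tert-butyldimethylsilyloxy)-3-hydroxytetradecanoate | CC[C@H](O[Si](C)(C)C(C)(C)C)CCCCCCCC[C@@H](O)CC(=O)OCC
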